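| setting | amber | autumn | noon | summer | dawn | midnight | dusk |
|---|---|---|---|---|---|---|---|
| E | 0.35 M | 0.32 M | 1.2 M | 0.50 M | 0.60 M | 0.32 M | 0.32 M |
| J | 3.5 mol% | 3.5 mol% | 1.2 mol% | 2 mol% | 3.5 mol% | 3.5 mol% | 2.5 mol% |
| temperature | 50 °C | 20 °C | 50 °C | 35 °C | 50 °C | 50 °C | 20 °C |
| remark | run made earlier |  |  |  |  |  |  |
| time |  | 20 min | 20 min | 20 min | 20 min | 20 min | 20 min |

amber run (percent of the E charged)

| time / min | Q / % |
|---|---|
| 1.33 | 9 |
| 2.50 | 19 |
| 4.00 | 35 |
| 5.00 | 43 |
| 6.00 | 51 |
| 8.00 | 67 |

(readings scatter by 2 percentage points)

- the earlier runs were read with a standard deviation of 2 percentage points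
- the earlier runs do not show what temperature does; that part of a forecast is a guess
- no earlier run changes the charge of J; that part of a forecast is a guess

* all flasks from highest to lowest amount of Q, in percent of the E charged, at 20 min (autumn / noon / summer / dawn / midnight / dusk)
* the same order at 2.5 h (autumn / noon / summer / dawn / midnight / dusk)
* the amount of Q, in percent of the E charged of the flask you put first, at 20 min
* the amount of Q, in percent of the E charged of the flask you put last, at 20 min

Amber loses its remaining E faster late than early. Taking the fraction left as one minus Q, I find it falling at 0.0709 /min up to the first reading and at 0.198 /min between the last two. Both are readings and carry the scatter of 2 percentage points. The early figure is a mean over a fall that is still speeding up, so it is no constant; the late one I treat as a pseudo-first-order constant, which gives a half-life of whatever E is left for as long as it holds.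

My ladder starts from the late figure, which gives 3.51 min, the clock of the fraction left; it describes amber at 33.0% left. Above it stands the same reckoning on the early mean, 9.77 min, which covers amber's first minutes down to 91.0% left and is no half-life of that flask. Then comes the asked time, 3.42 clock half-lives past amber's last reading. The top rung, 2.5 h, lies 40.5 half-lives past that reading, and amber, read up to 8.00 min, shows nothing of Q so late.

Midnight has the same loading and temperature as amber and slightly less E. I hold the clock unchanged and run it on from amber's last fraction. That leaves 3.08% of the E in midnight at 20 min, a loose figure given the scatter. For temperature and for the charge of J, I have a guess and no clock.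

The forecast, from the same runs, gives dawn > midnight > noon > summer > autumn > dusk at the first time and noon > summer > dawn > autumn > dusk > midnight at the second, with 95% on top and 12% at the bottom. Its ground: “So the rate looks roughly zero order in E and is presumably set by J.” It reads a line in Q, where I read a clock on the fraction left.

The flasks stand noon > midnight > dawn > summer > autumn > dusk at 20 min, from 90.3% in noon to 26.8% in dusk, and dusk > autumn > summer > noon > midnight > dawn at 2.5 h.

    E + J → Z + Q (k = 0.440 /M/min, Ea = 49.0 kJ/mol)
    Q + J ⇌ D + J, rate k2*[J]*[Q] forward; the back reaction follows from the equilibrium constant (K = 3.10, k = 4.20 /M/min, Ea = 45.0 kJ/mol, ΔH = −72.0 kJ/mol)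
    E + Z → Q + Z, rate k3*[Z]*[E] (k = 44.0 /M/min, Ea = 35.0 kJ/mol)
    2 J → G (k = 9.70 /M/min, Ea = 67.0 kJ/mol)
    (constants at 50 °C)

Midnight keeps 3.0% of its E against my 3.08%, while Q holds 87.0% and D 10.0%. The same rule read in dusk, from 88% left at 12 min to 72% at 20 min, gives 28.9 min, longer than 3.51 min; it reckons 35.1% at 50 min, where dusk holds 25%. In dusk at 13.0 min, E has a half-life of 34 min by its passing into Q and 32 h by E + J into Z + Q. At that moment in dusk, the passing of E into Q uses E at 56 times the rate of E + J into Z + Q.

(The earlier runs and the new flask are simulated with constants of no real substance; noise was put on by code.)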